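**Assumption:** the target has no stereocentre and no stereogenic double bond, so it is achiral and "single enantiomer" is met by the constitution alone.

**Retrosynthetic overview**
- Both benzene rings are bought; only the 4-pyranone ring of the chromone is built, and it is the only ring formed.
- Disconnection 1 (O1–C2, cyclodehydration): the chromone comes from a 1-(2-hydroxyaryl)-5-arylpentane-1,3-dione.
- Disconnection 2 (C3–C2 acyl bond, crossed Claisen): the diketone comes from 2'-hydroxy-4',5'-dimethoxyacetophenone and methyl dihydroferulate.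
- No protecting groups: both phenols are carried as phenoxides through the base step and are inert in the acid step.

**Step 1**
Reactants: 1 1-(2-hydroxy-4,5-dimethoxyphenyl)ethan-1-one (2'-hydroxy-4',5'-dimethoxyacetophenone); 2 methyl 3-(4-hydroxy-3-methoxyphenyl)propanoate (methyl dihydroferulate)
Product: 5 1-(2-hydroxy-4,5-dimethoxyphenyl)-5-(4-hydroxy-3-methoxyphenyl)pentane-1,3-dione, via ketone dilithio dianion 3 (not isolated), via ester lithium phenoxide 4 (not isolated)
Conditions: LiHMDS (3.5 equiv), THF, −78 °C, 1 first (1 h), then 2 (1.1 equiv), −78 °C → rt, 12 h; then 1 M HCl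
Reagents that add atoms: none
Why: Crossed Claisen condensation in which the methyl ketone of 1 is fully enolised as dianion 3, the remote phenol of 2 is parked as phenoxide 4 by the third equivalent of base without deactivating the non-conjugated ester, and deprotonation of the β-diketone product by the released methoxide drives C-acylation to completion, with no stereocentre formed.

**Step 2**
Reactants: 5 1-(2-hydroxy-4,5-dimethoxyphenyl)-5-(4-hydroxy-3-methoxyphenyl)pentane-1,3-dione
Product: 7 2-[2-(4-hydroxy-3-methoxyphenyl)ethyl]-6,7-dimethoxy-4H-chromen-4-one, via cyclic hemiketal 6 (not isolated)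
Conditions: conc. HCl (cat.), MeOH, reflux, 2 h
Reagents that add atoms: none
Why: Acid-catalysed cyclodehydration of a 1-(2-hydroxyaryl)-1,3-diketone (chromone ring closure), in which the ortho phenol adds to the C3 ketone to give hemiketal 6 and this loses water irreversibly to the conjugated 4-pyranone, while the aryl methyl ethers and the free guaiacol OH are inert to catalytic HCl in methanol and the transient racemic hemiketal carbon becomes sp2 so the product has no stereocentre.

**Compound list**
1 | 1-(2-hydroxy-4,5-dimethoxyphenyl)ethan-1-one | CC(=O)c1cc(OC)c(OC)cc1O | starting material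
2 | methyl 3-(4-hydroxy-3-methoxyphenyl)propanoate | COC(=O)CCc1ccc(O)c(OC)c1 | starting material
3 | dilithium 4,5-dimethoxy-2-(1-oxidoethenyl)phenolate (enolate/phenoxide dianion of 1) | [Li+].[Li+].[O-]C(=C)c1cc(OC)c(OC)cc1[O-] | intermediate
4 | lithium 2-methoxy-4-(3-methoxy-3-oxopropyl)phenolate (phenoxide of 2) | [Li+].[O-]c1ccc(CCC(=O)OC)cc1OC | intermediate
5 | 1-(2-hydroxy-4,5-dimethoxyphenyl)-5-(4-hydroxy-3-methoxyphenyl)pentane-1,3-dione | COc1cc(CCC(=O)CC(=O)c2cc(OC)c(OC)cc2O)ccc1O | intermediate
6 | 2-hydroxy-2-[2-(4-hydroxy-3-methoxyphenyl)ethyl]-6,7-dimethoxychroman-4-one (racemic, transient) | COc1cc(CCC2(O)CC(=O)c3cc(OC)c(OC)cc3O2)ccc1O | intermediate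
7 | 2-[2-(4-hydroxy-3-methoxyphenyl)ethyl]-6,7-dimethoxy-4H-chromen-4-one (CNP0120929.0, achiral) | COc1cc(CCc2cc(=O)c3cc(OC)c(OC)cc3o2)ccc1O | target

**Total step count:** 2
**Longest linear sequence:** 2

**Steps most likely to fail**
The route has only two steps, so both are ranked and there is no third.

Step 1 (highest risk). The unprotected phenoxide of 2 may aggregate or precipitate and slow the acylation, and the enolisable ester may self-condense. The fallback sets out from 2 and comes back to the route at 7.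
- 2 is O-benzylated (BnBr, K2CO3, acetone, reflux) to methyl 3-[4-(benzyloxy)-3-methoxyphenyl]propanoate F1.
- F1 is acylated onto dianion 3 (made from 1 with LiHMDS 2.5 equiv, THF, −78 °C → rt; then 1 M HCl) to give 5-[4-(benzyloxy)-3-methoxyphenyl]-1-(2-hydroxy-4,5-dimethoxyphenyl)pentane-1,3-dione F2.
- F2 is cyclodehydrated (conc. HCl cat., MeOH, reflux) to 2-{2-[4-(benzyloxy)-3-methoxyphenyl]ethyl}-6,7-dimethoxy-4H-chromen-4-one F3.
- Hydrogenolysis of the benzyl ether (H2 1 atm, 10% Pd/C, EtOAc–MeOH, rt) gives 7.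

Step 2. Dehydration may stall at hemiketal 6, or acidic methanol may cleave diketone 5 by retro-Claisen. The fallback avoids the diketone altogether and forms the side-chain C–C bond instead; it sets out from 1 and comes back to the route at 7.
- 1 is heated with N,N-dimethylacetamide dimethyl acetal (toluene, 110 °C) to give (E)-3-(dimethylamino)-1-(2-hydroxy-4,5-dimethoxyphenyl)but-2-en-1-one F4.
- Acid (conc. HCl, CH2Cl2, rt → reflux) closes F4 with loss of dimethylamine to 6,7-dimethoxy-2-methyl-4H-chromen-4-one F5.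
- Vinylogous aldol condensation of the acidic 2-methyl group with commercial 4-(benzyloxy)-3-methoxybenzaldehyde (NaOEt, EtOH, rt → reflux) gives (E)-2-{2-[4-(benzyloxy)-3-methoxyphenyl]ethenyl}-6,7-dimethoxy-4H-chromen-4-one F6.
- One hydrogenation (H2 1 atm, 10% Pd/C, EtOAc–MeOH, rt) saturates the styryl double bond and removes the benzyl group to give 7.

**Further compounds**
F1 | step 1 | methyl 3-[4-(benzyloxy)-3-methoxyphenyl]propanoate | COC(=O)CCc1ccc(OCc2ccccc2)c(OC)c1
F2 | step 1 | 5-[4-(benzyloxy)-3-methoxyphenyl]-1-(2-hydroxy-4,5-dimethoxyphenyl)pentane-1,3-dione | COc1cc(CCC(=O)CC(=O)c2cc(OC)c(OC)cc2O)ccc1OCc1ccccc1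
F3 | step 1 | 2-{2-[4-(benzyloxy)-3-methoxyphenyl]ethyl}-6,7-dimethoxy-4H-chromen-4-one | COc1cc(CCc2cc(=O)c3cc(OC)c(OC)cc3o2)ccc1OCc1ccccc1
F4 | step 2 | (E)-3-(dimethylamino)-1-(2-hydroxy-4,5-dimethoxyphenyl)but-2-en-1-one | CN(C)/C(C)=C/C(=O)c1cc(OC)c(OC)cc1O
F5 | step 2 | 6,7-dimethoxy-2-methyl-4H-chromen-4-one | Cc1cc(=O)c2cc(OC)c(OC)cc2o1
F6 | step 2 | (E)-2-{2-[4-(benzyloxy)-3-methoxyphenyl]ethenyl}-6,7-dimethoxy-4H-chromen-4-one | COc1cc(/C=C/c2cc(=O)c3cc(OC)c(OC)cc3o2)ccc1OCc1ccccc1
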